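**Retrosynthetic overview**
1. The target comes from acidic MOM removal, preceded by hydrogenolysis of the ArO–Bn ether and a benzylic acetate. This leads back to a C3-quaternary aldol adduct that still carries oxygen on the future vanillyl CH2.
2. The key disconnection is C3–CH(OH)Ar. It is an intermolecular aldol addition of the lithium enolate of 3-(methoxymethoxy)-4-(3,4-dimethoxybenzyl)butyrolactone to O-benzylvanillin, anti to the C4 substituent, and it sets C3.
3. The C3–O bond comes from Davis hydroxylation of (R)-4-(3,4-dimethoxybenzyl)butyrolactone, followed by MOM protection.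
4. The lactone C–O bond and C4 come from acid lactonisation of a hydroxy tert-butyl ester. That ester is made by Evans alkylation of the N-(3-arylpropanoyl)-(S)-4-benzyloxazolidinone with tert-butyl bromoacetate, which sets C4.
5. Ring order: both benzene rings are bought. The γ-lactone is the only ring formed (step 4), before either C3 substituent is installed.

Assumption: the SMILES is read as (3S,4S), natural (−)-trachelogenin, with the two benzyl groups trans and the tertiary OH cis to the 3,4-dimethoxybenzyl group. The strong bases are bought as titrated solutions.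

**Step 1**
Reactants: 1 3-(3,4-dimethoxyphenyl)propanoic acid; 2 (S)-4-benzyl-1,3-oxazolidin-2-one
Product: 4 (4S)-4-benzyl-3-[3-(3,4-dimethoxyphenyl)propanoyl]-1,3-oxazolidin-2-one, via mixed pivalic anhydride 3 (not isolated)
Conditions: t-BuCOCl (1.05 equiv), Et3N (2.5 equiv), THF, −20 °C, 1 h; then LiCl (1.1 equiv), 2, −20 °C → rt
Reagents that add atoms: pivaloyl chloride, CC(C)(C)C(=O)Cl (its acyl group is found in 3 only)
Why: In this mixed-anhydride N-acylation the LiCl-activated oxazolidinone attacks the unhindered acyl carbon of 3 rather than the pivaloyl carbon, and no stereocentre is touched.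

**Step 2**
Reactants: 4 the imide; 5 tert-butyl bromoacetate
Product: 7 tert-butyl (3R)-4-[(4S)-4-benzyl-2-oxo-1,3-oxazolidin-3-yl]-3-(3,4-dimethoxybenzyl)-4-oxobutanoate, via sodium Z-enolate 6 (not isolated)
Conditions: NaN(SiMe3)2 (1.1 equiv), THF, −78 °C, 45 min; then 5 (2 equiv), −78 → −30 °C
Reagents that add atoms: NaN(SiMe3)2, C[Si](C)(C)[N-][Si](C)(C)C.[Na+] (its Na+ is found in 6 only)
Why: In this Evans asymmetric alkylation the benzyl group of the (S)-auxiliary shields one face of the chelated Z-enolate, so the bromoacetate enters from the other face and sets the (R) centre (later C4 of the lactone) with dr typically above 95:5, the minor isomer being removed by chromatography or crystallisation.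

**Step 3**
Reactants: 7 the alkylated imide
Product: 8 tert-butyl (3R)-3-(3,4-dimethoxybenzyl)-4-hydroxybutanoate
Conditions: NaBH4 (4 equiv), THF/H2O 3:1, 0 °C → rt
Reagents that add atoms: none
Why: Reductive cleavage of the Evans auxiliary by borohydride is far faster at the activated imide carbonyl than at the tert-butyl ester, and it does not epimerise the adjacent centre.

**Step 4**
Reactants: 8 the hydroxy ester
Product: 9 (4R)-4-(3,4-dimethoxybenzyl)dihydrofuran-2(3H)-one
Conditions: p-TsOH·H2O (10 mol %), toluene, 90 °C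
Reagents that add atoms: none
Why: Acid-catalysed tert-butyl ester cleavage and 5-exo lactonisation closes the only ring to be built, isobutene leaves as a gas, and the stereocentre takes no part.

**Step 5**
Reactants: 9 the lactone
Product: 11 (3R,4S)-4-(3,4-dimethoxybenzyl)-3-hydroxydihydrofuran-2(3H)-one (OH trans to the benzyl group), via sodium enolate 10 (not isolated)
Conditions: NaN(SiMe3)2 (1.2 equiv), THF, −78 °C, 30 min; then 2-(phenylsulfonyl)-3-phenyloxaziridine (1.5 equiv), −78 °C, 1 h; AcOH quench
Reagents that add atoms: 2-(phenylsulfonyl)-3-phenyloxaziridine, O=S(=O)(c1ccccc1)N1OC1c1ccccc1 (oxygen atom); NaN(SiMe3)2, C[Si](C)(C)[N-][Si](C)(C)C.[Na+] (its Na+ is found in 10 only)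
Why: In this Davis oxidation oxygen is transferred to the enolate face anti to the C4 benzyl group to give mainly the trans isomer, and any cis isomer is carried along because C3 becomes planar again in step 7.

**Step 6**
Reactants: 11 the hydroxy lactone
Product: 12 (3R,4S)-4-(3,4-dimethoxybenzyl)-3-(methoxymethoxy)dihydrofuran-2(3H)-one
Conditions: MOMCl (3 equiv), i-Pr2NEt (4 equiv), n-Bu4NI (cat.), CH2Cl2, 0 → 40 °C
Reagents that add atoms: chloromethyl methyl ether (MOMCl), COCCl
Why: MOM ether formation under amine-base conditions masks the OH as a base-stable acetal that, unlike a silyl group, cannot migrate to the neighbouring alkoxide formed in the aldol step.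

**Step 7 (key step)**
Reactants: 12 the MOM ether; 13 4-benzyloxy-3-methoxybenzaldehyde (O-benzylvanillin)
Product: 15 (3R,4S)-3-[(4-benzyloxy-3-methoxyphenyl)(hydroxy)methyl]-4-(3,4-dimethoxybenzyl)-3-(methoxymethoxy)dihydrofuran-2(3H)-one (both carbinol epimers), via lithium enolate 14 (not isolated)
Conditions: LiN(i-Pr)2 (1.15 equiv, commercial solution), THF, −78 °C, 1 h; then 13 (1.3 equiv) in THF, −78 °C, 2 h; AcOH in THF at −78 °C
Reagents that add atoms: LiN(i-Pr)2, CC(C)[N-]C(C)C.[Li+] (its Li+ is found in 14 only)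
Why: In this intermolecular lithium-enolate aldol addition the aldehyde attacks the planar enolate 14 on the face anti to the C4 benzyl group (pushed pseudoaxial by A(1,2) strain with the C3 oxygen), so the new C–C bond is trans and the C3 oxygen cis to that group as in the target, while the carbinol epimers do not matter because that centre is removed in step 9.

**Step 8**
Reactants: 15 the aldol adduct
Product: 16 (3R,4S)-3-[acetoxy(4-benzyloxy-3-methoxyphenyl)methyl]-4-(3,4-dimethoxybenzyl)-3-(methoxymethoxy)dihydrofuran-2(3H)-one (both epimers)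
Conditions: Ac2O (3 equiv), DMAP (cat.), pyridine, rt
Reagents that add atoms: acetic anhydride, CC(=O)OC(C)=O
Why: DMAP-catalysed acylation turns the benzylic OH into a leaving group under conditions too mild for retro-aldol, and elimination is impossible because C3 bears no hydrogen.

**Step 9**
Reactants: 16 the acetate
Product: 18 (3S,4S)-4-(3,4-dimethoxybenzyl)-3-(4-hydroxy-3-methoxybenzyl)-3-(methoxymethoxy)dihydrofuran-2(3H)-one, via phenol acetate 17 (not isolated)
Conditions: H2 (4 bar), 10% Pd/C, EtOAc, 40 °C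
Reagents that add atoms: none
Why: In this neutral heterogeneous hydrogenolysis the phenolic benzyl ether falls first and the resulting 4-hydroxybenzylic acetate 17 then loses its benzylic C–O bond (directly or through its p-quinone methide), which avoids the acid-induced Friedel–Crafts closure to an aryltetralin and leaves C3, C4, the MOM group and the lactone untouched.

**Step 10**
Reactants: 18 O-MOM-trachelogenin
Product: 19 (−)-trachelogenin, (3S,4S)-4-(3,4-dimethoxybenzyl)-3-hydroxy-3-(4-hydroxy-3-methoxybenzyl)dihydrofuran-2(3H)-one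
Conditions: conc. HCl (cat.), MeOH, 45 °C
Reagents that add atoms: none
Why: Acid-catalysed transacetalisation moves the CH2 unit of the MOM group to methanol, the tertiary carbinol next to the carbonyl does not ionise, and the substituted γ-lactone stays closed, so neither stereocentre changes.

**Compound list**
1 | 3-(3,4-dimethoxyphenyl)propanoic acid | COc1ccc(CCC(=O)O)cc1OC | starting material
2 | (S)-4-benzyl-1,3-oxazolidin-2-one | O=C1N[C@@H](Cc2ccccc2)CO1 | starting material
3 | 3-(3,4-dimethoxyphenyl)propanoic pivalic anhydride | COc1ccc(CCC(=O)OC(=O)C(C)(C)C)cc1OC | intermediate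
4 | (4S)-4-benzyl-3-[3-(3,4-dimethoxyphenyl)propanoyl]-1,3-oxazolidin-2-one | COc1ccc(CCC(=O)N2[C@@H](Cc3ccccc3)COC2=O)cc1OC | intermediate
5 | tert-butyl bromoacetate | CC(C)(C)OC(=O)CBr | starting material
6 | sodium (Z)-enolate of 4 | COc1ccc(C/C=C(\[O-])N2[C@@H](Cc3ccccc3)COC2=O)cc1OC.[Na+] | intermediate
7 | tert-butyl (3R)-4-[(4S)-4-benzyl-2-oxo-1,3-oxazolidin-3-yl]-3-(3,4-dimethoxybenzyl)-4-oxobutanoate | COc1ccc(C[C@H](CC(=O)OC(C)(C)C)C(=O)N2[C@@H](Cc3ccccc3)COC2=O)cc1OC | intermediate
8 | tert-butyl (3R)-3-(3,4-dimethoxybenzyl)-4-hydroxybutanoate | COc1ccc(C[C@H](CC(=O)OC(C)(C)C)CO)cc1OC | intermediate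
9 | (4R)-4-(3,4-dimethoxybenzyl)dihydrofuran-2(3H)-one | COc1ccc(C[C@H]2COC(=O)C2)cc1OC | intermediate
10 | sodium enolate of 9 | C1=C([O-])OC[C@@H]1Cc1ccc(OC)c(OC)c1.[Na+] | intermediate
11 | (3R,4S)-4-(3,4-dimethoxybenzyl)-3-hydroxydihydrofuran-2(3H)-one | O[C@H]1C(=O)OC[C@@H]1Cc1ccc(OC)c(OC)c1 | intermediate
12 | (3R,4S)-4-(3,4-dimethoxybenzyl)-3-(methoxymethoxy)dihydrofuran-2(3H)-one | COCO[C@H]1C(=O)OC[C@@H]1Cc1ccc(OC)c(OC)c1 | intermediate
13 | 4-benzyloxy-3-methoxybenzaldehyde | COc1cc(C=O)ccc1OCc1ccccc1 | starting material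
14 | lithium enolate of 12 | COCOC1=C([O-])OC[C@@H]1Cc1ccc(OC)c(OC)c1.[Li+] | intermediate
15 | (3R,4S)-3-[(4-benzyloxy-3-methoxyphenyl)(hydroxy)methyl]-4-(3,4-dimethoxybenzyl)-3-(methoxymethoxy)dihydrofuran-2(3H)-one, carbinol epimers | COCO[C@]1(C(O)c2ccc(OCc3ccccc3)c(OC)c2)C(=O)OC[C@@H]1Cc1ccc(OC)c(OC)c1 | intermediate
16 | (3R,4S)-3-[acetoxy(4-benzyloxy-3-methoxyphenyl)methyl]-4-(3,4-dimethoxybenzyl)-3-(methoxymethoxy)dihydrofuran-2(3H)-one, epimers | COCO[C@]1(C(OC(C)=O)c2ccc(OCc3ccccc3)c(OC)c2)C(=O)OC[C@@H]1Cc1ccc(OC)c(OC)c1 | intermediate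
17 | (3R,4S)-3-[acetoxy(4-hydroxy-3-methoxyphenyl)methyl]-4-(3,4-dimethoxybenzyl)-3-(methoxymethoxy)dihydrofuran-2(3H)-one, epimers | COCO[C@]1(C(OC(C)=O)c2ccc(O)c(OC)c2)C(=O)OC[C@@H]1Cc1ccc(OC)c(OC)c1 | intermediate
18 | (3S,4S)-4-(3,4-dimethoxybenzyl)-3-(4-hydroxy-3-methoxybenzyl)-3-(methoxymethoxy)dihydrofuran-2(3H)-one | COCO[C@]1(Cc2ccc(O)c(OC)c2)C(=O)OC[C@@H]1Cc1ccc(OC)c(OC)c1 | intermediate
19 | (−)-trachelogenin | COc1cc(C[C@@]2(O)C(=O)OC[C@@H]2Cc2ccc(OC)c(OC)c2)ccc1O | target

**Totals**
Total step count: 10. Longest linear sequence: 10 (1 → 19).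

**Steps most likely to fail**

Step 7. The addition builds a congested quaternary centre with an electron-rich aldehyde. It may therefore revert or stop short, and the facial selectivity must be high. The fallback sets out from 12 and 13 and comes back at 18.
- Aldehyde 13 is reduced with NaBH4 (MeOH, 0 °C) to (4-benzyloxy-3-methoxyphenyl)methanol F1.
- PBr3 (Et2O, 0 °C) converts this into 4-benzyloxy-3-methoxybenzyl bromide F2.
- Enolate 14, made from 12 as before but in THF/DMPU, is then alkylated irreversibly (SN2) by the bromide on the same face, anti to the C4 substituent.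
- This gives (3S,4S)-3-(4-benzyloxy-3-methoxybenzyl)-4-(3,4-dimethoxybenzyl)-3-(methoxymethoxy)dihydrofuran-2(3H)-one F3.
- Simple O-debenzylation (H2, 1 bar, 10% Pd/C, EtOAc) delivers 18.

Step 9. The benzylic C–O bond sits next to a quaternary carbon, and the reaction may stall after the easy O-debenzylation. The fallback sets out from 16 and comes back at 18.
- A short hydrogenolysis (H2, 1 bar, 10% Pd/C, EtOAc, rt) is stopped at the phenol acetate 17, which is isolated.
- Compound 17 is treated with NaBH4 in THF/i-PrOH at 0 °C.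
- The phenoxide expels acetate by 1,6-elimination to give the p-quinone methide of the C3 side chain F4.
- This intermediate cannot tautomerise, because the neighbouring carbon is quaternary. It takes up hydride at the exocyclic carbon (1,6-addition) to give 18.
- The hindered lactone survives the brief cold exposure.

Step 5. Unsubstituted lactone enolates can add to the sulfonimine by-product or give only moderate conversion. The fallback sets out from 9 and comes back at 11.
- Lactone 9 is converted with LiN(i-Pr)2 and Me3SiCl (THF, −78 °C) into the silyl ketene acetal {[(4R)-4-(3,4-dimethoxybenzyl)-4,5-dihydrofuran-2-yl]oxy}trimethylsilane F5.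
- Rubottom oxidation with mCPBA (CH2Cl2/hexane, 0 °C) epoxidises the face anti to the benzyl group.
- After silyl migration this gives (3R,4S)-4-(3,4-dimethoxybenzyl)-3-(trimethylsilyloxy)dihydrofuran-2(3H)-one F6.
- 1 M HCl in THF cleaves the silyl ether to 11.

**Further compounds**
F1 | step 7 | (4-benzyloxy-3-methoxyphenyl)methanol | COc1cc(CO)ccc1OCc1ccccc1
F2 | step 7 | 4-benzyloxy-3-methoxybenzyl bromide | COc1cc(CBr)ccc1OCc1ccccc1
F3 | step 7 | (3S,4S)-3-(4-benzyloxy-3-methoxybenzyl)-4-(3,4-dimethoxybenzyl)-3-(methoxymethoxy)dihydrofuran-2(3H)-one | COCO[C@]1(Cc2ccc(OCc3ccccc3)c(OC)c2)C(=O)OC[C@@H]1Cc1ccc(OC)c(OC)c1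
F4 | step 9 | p-quinone methide, 4-(3,4-dimethoxybenzyl)-3-[(3-methoxy-4-oxocyclohexa-2,5-dien-1-ylidene)methyl]-3-(methoxymethoxy)dihydrofuran-2(3H)-one with the ring configuration of 17 | COCO[C@]1(C=C2C=CC(=O)C(OC)=C2)C(=O)OC[C@@H]1Cc1ccc(OC)c(OC)c1
F5 | step 5 | {[(4R)-4-(3,4-dimethoxybenzyl)-4,5-dihydrofuran-2-yl]oxy}trimethylsilane | C1=C(O[Si](C)(C)C)OC[C@@H]1Cc1ccc(OC)c(OC)c1
F6 | step 5 | (3R,4S)-4-(3,4-dimethoxybenzyl)-3-(trimethylsilyloxy)dihydrofuran-2(3H)-one | C[Si](C)(C)O[C@H]1C(=O)OC[C@@H]1Cc1ccc(OC)c(OC)c1
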